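## The problem

The target **11**, (2S)-5,7-dihydroxy-2-(4-methoxyphenyl)-6-(3-methylbut-2-en-1-yl)chroman-4-one, is a flavanone. Ring C (O1, C2, C3, C4, C4a, C8a) is fused to a phloroglucinol-type ring A that carries hydroxyls at C5 and C7, a prenyl group at C6 between them and one hydrogen at C8. A 4-methoxyphenyl ring B sits on C2.

Ring A poses the regiochemical question. The two oxygens ortho to the acyl carbon must be told apart: the one next to C8–H becomes O1, the one wedged between the carbonyl and the prenyl group stays as the 5-hydroxyl. The wrong choice gives the 8-prenyl isomer.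

C2 is the only stereocentre, so nothing in the molecule can direct it and a chiral catalyst or reagent must set it. It is also fragile: base, and hot acid, open ring C to the 2'-hydroxychalcone by retro-oxa-Michael reaction and reclose it without memory. Every operation after C2 is set must therefore stay near neutral.

The prenyl alkene between two phenols closes to a 2,2-dimethylchroman under strong acid, is dehydrogenated by quinone oxidants once a neighbouring phenol is free, and is lost on hydrogenation. Free phenols would also quench a carbenoid by O–H insertion.

The enabling feature is that C2 carries exactly one hydrogen and is bound to O1 and to an anisyl ring, while C3 is a methylene next to the C4 ketone. Read backwards, C2–H and the C2–C3 bond are what remains after a carbene at C3 has inserted into a CH2 of a 4-methoxybenzyl ether on O1. C3 and C4 are then simply the acetyl group of an acylphloroglucinol.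

## Retrosynthesis

**11 from 10.** Only the two O–Si bonds at O5 and O7 are cut, giving the bis-silyl ether **10**. Silyl ethers are preferred over acetals or benzyl ethers for three reasons: they come off with buffered fluoride (no base to open ring C, no strong acid to cyclise the prenyl group), they have no C–H bond alpha to oxygen, and their oxygens are poor donors. The forward step only has to be non-basic.

**10 from 9.** The C2–C3 bond is cut, which opens ring C and turns the stereocentre into the prochiral CH2 of an anisylmethyl ether. The precursor is the diazoketone **9**. The neighbouring cuts are less attractive: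
- O1–C2 (chalcone oxa-Michael closure) is reversible and hard to render enantioselective on a 5,7-dioxygenated ring.
- C2–aryl (conjugate addition to a chromone) needs a chromone to be built first.
- C4–C4a (acylation of the arene) would place the stereocentre in a fragment prone to elimination.

**9** has no ring C and no stereocentre. The forward reaction must select one of two enantiotopic benzylic hydrogens and must prefer C–H insertion over attack at O1.

**9 from 7 (through 8).** The C3–N bond is cut. The diazo group is put on the methyl ketone **7** by trifluoroacetylation to the diketone **8** and diazo transfer with loss of the activating group. This keeps the acetyl group of the starting material as C3/C4; an acid chloride and diazomethane would require a benzoic acid series instead. The forward step needs a kinetic enolate at low temperature so that the ortho silyl group does not migrate.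

**7 from 6, 6 from 4 and 5, 4 from 3.** Three O–Si or O–C bonds are cut in the reverse of the order of hydroxyl reactivity in **3**. The hydroxyl para to the acetyl group is the most acidic and not chelated, so it takes the triisopropylsilyl group first (**4**). Of the two ortho hydroxyls, the one next to the ring hydrogen is less hindered and takes the 4-methoxybenzyl group from alcohol **5** under Mitsunobu conditions (**6**). No base is present, so the aryl silyl ether is safe. The last hydroxyl, between carbonyl and prenyl, is silylated with the reactive triflate (**7**). This sequence decides 6- versus 8-prenyl, and it follows the intrinsic bias of the ring.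

**3 from 1 and 2.** The bond between ring carbon C6 and the prenyl CH2 is cut. Because 2,4,6-trihydroxyacetophenone **1** is symmetric, C-alkylation with prenyl bromide **2** has no regiochemical issue; only over-alkylation must be held back.

## Roads not taken

**Alternative 1:** The cut is O1–C8a. The open-chain diol A2, (1R,3S)-1-[2-bromo-4,6-bis(methoxymethoxy)-5-(3-methylbut-2-en-1-yl)phenyl]-3-(4-methoxyphenyl)propane-1,3-diol, would be closed with CuI, 1,10-phenanthroline and Cs2CO3 (Ullmann-type etherification with monovalent copper) to the flavan-4-ol A1. Oxidation at C4 and removal of the two acetals would follow.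
- Merits: C2 is a carbinol set beforehand by well-tried asymmetric reduction or aldol chemistry, and its C–O bond is not touched in the coupling. The bromine fixes which carbon becomes C8a. The C4 hydroxyl cannot compete, since it would form a four-membered ring.
- Weak points: A2 needs a bromine on a ring that already holds the prenyl alkene, so electrophilic bromination must spare the alkene. The aryl bromide is electron-rich and flanked on both sides, so the coupling needs heat, and a 4-methoxybenzylic alkoxide can eliminate under hot carbonate. After closure come an oxidation and an acidic acetal cleavage next to the prenyl group, the conditions under which chroman formation and erosion at C2 are most to be feared.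
- Comparison: in security of optical purity this road is better than the chosen one, which rests on a catalyst-controlled C–H selection. The chosen plan sets against it roughly half the number of steps, the correct oxidation level at C4 from the start, and a last step free of acid and base.

**Alternative 2:** The cuts are O1–C8a and C4–C4a. Fluoride would strip the silyl and triflate groups from A5, 3,5-bis(methoxymethoxy)-4-(3-methylbut-2-en-1-yl)-2-(trimethylsilyl)phenyl trifluoromethanesulfonate. The alkoxide of the hydroxy ester A4, methyl (3S)-3-hydroxy-3-(4-methoxyphenyl)propanoate, would add at C8a, as the C5 alkoxy group dictates, and the carbanion left at C4a would close onto the ester to give the flavanone A3.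
- Merits: this is the most convergent plan. Both ring C bonds form in one operation at the ketone oxidation level, and A4 is available by asymmetric hydrogenation of the keto ester.
- Weak points: A5 is a hexasubstituted benzene and costs a long sequence. The aryl anion formed from an aliphatic alkoxide is usually protonated faster than it acylates an ester. The alkoxide of A4 can undergo retro-aldol cleavage or eliminate to the cinnamate. A3 would form in a basic fluoride medium, where ring opening threatens C2. The acetals again need acid at the end.
- Comparison: in convergence and in the source of chirality it is better. The chosen plan sets against it a short linear sequence from a cheap symmetric arene and a key step with one uncertain event, not three.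

**Alternative 3:** The cuts run through ring A (C5–C6, C7–C8, C4a–C5, with C8–C8a made by migration). Irradiation of the diazoketone A7, (2S)-6-(2-diazoacetyl)-2-(4-methoxyphenyl)-2,3-dihydro-4H-pyran-4-one, would trigger a Wolff rearrangement. The resulting ketene would add the siloxyalkyne A8, triisopropyl[(5-methylhex-4-en-1-yn-1-yl)oxy]silane, and four-electron ring opening, six-electron ring closure and tautomerisation would give A6.
- Merits: the positions of 5-OH, prenyl, O7 and C8–H follow from the mechanism, so no hydroxyl differentiation is needed. On this point it is clearly better than the chosen plan. The 5-hydroxyl emerges free and only one desilylation remains.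
- Weak points: A7 needs an asymmetric hetero-Diels–Alder reaction and a carboxyl-to-diazoketone conversion. Its enone chromophore absorbs in the same region as the diazoketone. Its C2 sits beta to a ketone and can open. A8 is a skipped enyne ynol ether that is laborious to make and to store. Two fragments of four to five steps each make the route longer.
- Comparison: the chosen plan takes ring A ready-made and has to set hydroxyl differentiation against the built-in regiocontrol of this road. That differentiation runs with the natural reactivity order of the three hydroxyls.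

Key step: step 6

Assumption: the sense of induction of Rh2(PTTL)4, dirhodium tetrakis[N-phthaloyl-tert-leucinate], in this insertion cannot be predicted with certainty. The catalyst enantiomer that delivers the 2S product would be assigned by a first trial.

## Route

Step 1
Reactants: 1 2,4,6-trihydroxyacetophenone; 2 prenyl bromide (1-bromo-3-methylbut-2-ene)
Product: 3 1-[2,4,6-trihydroxy-3-(3-methylbut-2-en-1-yl)phenyl]ethanone
Conditions: 2 (1.0 equiv), DBU (1.1 equiv), THF, 0 °C to rt
Reagents that add atoms: none
Why: C-alkylation of the ambident phloroglucinol phenolate by the soft allylic bromide in a weakly polar medium; the two free ring positions of 1 are equivalent, so only the degree of alkylation has to be held back by using one equivalent of 2 and recovering unreacted 1.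

Step 2
Reactants: 3 1-[2,4,6-trihydroxy-3-(3-methylbut-2-en-1-yl)phenyl]ethanone
Product: 4 1-[2,6-dihydroxy-3-(3-methylbut-2-en-1-yl)-4-(triisopropylsilyloxy)phenyl]ethanone
Conditions: TIPSCl (1.05 equiv), imidazole, DMF, 0 °C
Reagents that add atoms: triisopropylsilyl chloride, CC(C)[Si](Cl)(C(C)C)C(C)C
Why: Selective silylation of a phenol with a silyl chloride and imidazole; the hydroxyl para to the acetyl group is the most acidic and is not chelated, while the two ortho hydroxyls are held back by hydrogen bonding to the carbonyl and by the bulk of the reagent.

Step 3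
Reactants: 4 1-[2,6-dihydroxy-3-(3-methylbut-2-en-1-yl)-4-(triisopropylsilyloxy)phenyl]ethanone; 5 4-methoxybenzyl alcohol
Product: 6 1-[2-hydroxy-6-(4-methoxybenzyloxy)-3-(3-methylbut-2-en-1-yl)-4-(triisopropylsilyloxy)phenyl]ethanone
Conditions: 5 (1.05 equiv), PPh3, DIAD, THF, 0 °C to rt
Reagents that add atoms: none
Why: Mitsunobu etherification of a phenol, run without base so that the aryl silyl ether is not touched. Of the two ortho hydroxyls the one flanked by the ring hydrogen should react, as in the known dialkylation pattern of 3-alkylphloroacetophenones, and the remaining hydroxyl between carbonyl and prenyl stays chelated and resists a second alkylation.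

Step 4
Reactants: 6 1-[2-hydroxy-6-(4-methoxybenzyloxy)-3-(3-methylbut-2-en-1-yl)-4-(triisopropylsilyloxy)phenyl]ethanone
Product: 7 1-[2-(tert-butyldimethylsilyloxy)-6-(4-methoxybenzyloxy)-3-(3-methylbut-2-en-1-yl)-4-(triisopropylsilyloxy)phenyl]ethanone
Conditions: TBSOTf (1.3 equiv), 2,6-lutidine, CH2Cl2, −40 to 0 °C
Reagents that add atoms: tert-butyldimethylsilyl trifluoromethanesulfonate, CC(C)(C)[Si](C)(C)OS(=O)(=O)C(F)(F)F
Why: Silylation of a hindered, chelated phenol with a silyl triflate and a hindered pyridine base; 2,6-lutidine at this temperature should not enolise the methyl ketone, so O-silylation of the phenol is the only expected reaction.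

Step 5
Reactants: 7 1-[2-(tert-butyldimethylsilyloxy)-6-(4-methoxybenzyloxy)-3-(3-methylbut-2-en-1-yl)-4-(triisopropylsilyloxy)phenyl]ethanone
Product: 9 2-diazo-1-[2-(tert-butyldimethylsilyloxy)-6-(4-methoxybenzyloxy)-3-(3-methylbut-2-en-1-yl)-4-(triisopropylsilyloxy)phenyl]ethanone, via trifluoroacetyl diketone 8 (not isolated)
Conditions: LiN(SiMe3)2, THF, −78 °C; CF3CO2CH2CF3, −78 °C; NH4Cl(aq) work-up; then MsN3, Et3N, H2O (1 equiv), MeCN, rt
Reagents that add atoms: 2,2,2-trifluoroethyl trifluoroacetate, O=C(OCC(F)(F)F)C(F)(F)F (its atoms stay only in 8); methanesulfonyl azide, CS(=O)(=O)N=[N+]=[N-]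
Why: Detrifluoroacetylative diazo transfer (Danheiser variant of the Regitz reaction): the kinetic lithium enolate is trifluoroacetylated, and the activated diketone 8 takes the diazo group from the sulfonyl azide with loss of the trifluoroacetyl group as the N-sulfonyl amide. The short enolate lifetime at −78 °C should keep the ortho silyl group from migrating to the enolate oxygen.

Step 6
Reactants: 9 2-diazo-1-[2-(tert-butyldimethylsilyloxy)-6-(4-methoxybenzyloxy)-3-(3-methylbut-2-en-1-yl)-4-(triisopropylsilyloxy)phenyl]ethanone
Product: 10 (2S)-5-(tert-butyldimethylsilyloxy)-2-(4-methoxyphenyl)-6-(3-methylbut-2-en-1-yl)-7-(triisopropylsilyloxy)chroman-4-one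
Conditions: Rh2(PTTL)4 (2 mol %), 4 Å MS, CH2Cl2, 0 °C, slow addition of 9 (final 0.01 M)
Reagents that add atoms: none
Why: Rh2(PTTL)4 takes up the diazo carbon of 9 with loss of N2 to give an electrophilic divalent rhodium carbenoid at C3, which inserts into one benzylic C–H bond of the 4-methoxybenzyl group on O1 through a concerted, asynchronous three-centre transition state with hydride-like transfer, forming C2–C3. The closest known reaction type is the dirhodium-carboxylate-catalysed C–H insertion of ortho-alkoxyaryl diazoketones into the ether CH2 to give chroman-4-ones, which has also been run with chiral carboxylates. Ring C closes as a six-membered ring by 1,6-insertion (carbenoid carbon, C4, C4a, C8a, O1, benzylic carbon), the usual 1,5-position being O1 itself. C2 is the only new stereocentre and is set by the catalyst: the phthalimido walls of the four tert-leucinate ligands distinguish the two enantiotopic benzylic hydrogens, and the catalyst enantiomer that gives 2S is the one used. The step needs chemoselectivity for C–H insertion over attack of O1 on the carbenoid (oxonium ylide, then 1,2-shift of the benzyl group to a benzofuranone), over addition to the anisyl ring and over reaction with the prenyl alkene. The substrate should secure this because the benzylic C–H bond is doubly activated by O1 and the anisyl ring, the O1 lone pair is drawn into the ortho-acyl arene, the silyl ethers on O5 and O7 have no alpha C–H bond and shield their oxygens, and the prenyl group sits meta to the acyl arm and cannot reach the carbenoid. Slow addition at low concentration suppresses carbene dimerisation, and the neutral medium leaves the new flavanone closed.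

Step 7
Reactants: 10 (2S)-5-(tert-butyldimethylsilyloxy)-2-(4-methoxyphenyl)-6-(3-methylbut-2-en-1-yl)-7-(triisopropylsilyloxy)chroman-4-one
Product: 11 (2S)-5,7-dihydroxy-2-(4-methoxyphenyl)-6-(3-methylbut-2-en-1-yl)chroman-4-one
Conditions: HF·pyridine, excess pyridine, THF, 0 °C to rt
Reagents that add atoms: none
Why: Fluoride-driven cleavage of both aryl silyl ethers through Si–F bond formation; pyridine-buffered HF is not basic enough to open ring C by retro-oxa-Michael reaction and not acidic enough to cyclise the prenyl group onto a phenol, so C2 should keep its configuration.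

## Compound list

1 | 2,4,6-trihydroxyacetophenone | CC(=O)c1c(O)cc(O)cc1O | starting material
2 | prenyl bromide (1-bromo-3-methylbut-2-ene) | CC(C)=CCBr | starting material
3 | 1-[2,4,6-trihydroxy-3-(3-methylbut-2-en-1-yl)phenyl]ethanone | CC(=O)c1c(O)cc(O)c(CC=C(C)C)c1O | intermediate
4 | 1-[2,6-dihydroxy-3-(3-methylbut-2-en-1-yl)-4-(triisopropylsilyloxy)phenyl]ethanone | CC(=O)c1c(O)cc(O[Si](C(C)C)(C(C)C)C(C)C)c(CC=C(C)C)c1O | intermediate
5 | 4-methoxybenzyl alcohol | COc1ccc(CO)cc1 | starting material
6 | 1-[2-hydroxy-6-(4-methoxybenzyloxy)-3-(3-methylbut-2-en-1-yl)-4-(triisopropylsilyloxy)phenyl]ethanone | CC(=O)c1c(OCc2ccc(OC)cc2)cc(O[Si](C(C)C)(C(C)C)C(C)C)c(CC=C(C)C)c1O | intermediate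
7 | 1-[2-(tert-butyldimethylsilyloxy)-6-(4-methoxybenzyloxy)-3-(3-methylbut-2-en-1-yl)-4-(triisopropylsilyloxy)phenyl]ethanone | CC(=O)c1c(OCc2ccc(OC)cc2)cc(O[Si](C(C)C)(C(C)C)C(C)C)c(CC=C(C)C)c1O[Si](C)(C)C(C)(C)C | intermediate
8 | 1-[2-(tert-butyldimethylsilyloxy)-6-(4-methoxybenzyloxy)-3-(3-methylbut-2-en-1-yl)-4-(triisopropylsilyloxy)phenyl]-4,4,4-trifluorobutane-1,3-dione | FC(F)(F)C(=O)CC(=O)c1c(OCc2ccc(OC)cc2)cc(O[Si](C(C)C)(C(C)C)C(C)C)c(CC=C(C)C)c1O[Si](C)(C)C(C)(C)C | intermediate
9 | 2-diazo-1-[2-(tert-butyldimethylsilyloxy)-6-(4-methoxybenzyloxy)-3-(3-methylbut-2-en-1-yl)-4-(triisopropylsilyloxy)phenyl]ethanone | COc1ccc(COc2cc(O[Si](C(C)C)(C(C)C)C(C)C)c(CC=C(C)C)c(O[Si](C)(C)C(C)(C)C)c2C(=O)C=[N+]=[N-])cc1 | intermediate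
10 | (2S)-5-(tert-butyldimethylsilyloxy)-2-(4-methoxyphenyl)-6-(3-methylbut-2-en-1-yl)-7-(triisopropylsilyloxy)chroman-4-one | COc1ccc([C@@H]2CC(=O)c3c(cc(O[Si](C(C)C)(C(C)C)C(C)C)c(CC=C(C)C)c3O[Si](C)(C)C(C)(C)C)O2)cc1 | intermediate
11 | (2S)-5,7-dihydroxy-2-(4-methoxyphenyl)-6-(3-methylbut-2-en-1-yl)chroman-4-one | COc1ccc([C@@H]2CC(=O)c3c(cc(O)c(CC=C(C)C)c3O)O2)cc1 | target

## Step count and risk

Total step count: 7. Longest linear sequence: 7 steps, from 1 to 11.

**Step 6 (key step).** The carbenoid may be captured by the lone pair of O1 before it reaches the benzylic C–H bond, followed by 1,2-shift of the readily migrating 4-methoxybenzyl group. Discrimination between the two enantiotopic hydrogens may also be weak, because an acceptor-only carbenoid reacts through an early transition state. The fallback gives up the C2–C3 bond formation and makes the C2–aryl bond instead. It sets out from 7 and returns at 10.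
- Oxidative removal of the 4-methoxybenzyl group with DDQ in wet CH2Cl2 should give 1-[2-(tert-butyldimethylsilyloxy)-6-hydroxy-3-(3-methylbut-2-en-1-yl)-4-(triisopropylsilyloxy)phenyl]ethanone F1. The freed hydroxyl is not next to the prenyl group, so no chromene can form.
- Condensation with N,N-dimethylformamide dimethyl acetal should give the enaminone (E)-3-(dimethylamino)-1-[2-(tert-butyldimethylsilyloxy)-6-hydroxy-3-(3-methylbut-2-en-1-yl)-4-(triisopropylsilyloxy)phenyl]prop-2-en-1-one F2.
- Mild acid should close F2 to the chromone 5-(tert-butyldimethylsilyloxy)-6-(3-methylbut-2-en-1-yl)-7-(triisopropylsilyloxy)-4H-chromen-4-one F3.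
- Asymmetric 1,4-addition of 4-methoxyphenylboronic acid to F3 should then give 10. The catalyst would be a monovalent rhodium complex made from [Rh(OH)(cod)]2 and an electron-poor chiral biaryl bisphosphine, in CH2Cl2/water at room temperature. This reaction type is established for chromones.

**Step 5.** At the enolate stage the tert-butyldimethylsilyl group may migrate from the ortho oxygen to the enolate oxygen, since the phenoxide is the better leaving group, and the aryl silyl ether may also be attacked during the aqueous amine stage. The fallback avoids any strong base. It sets out from 7 and returns at 9.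
- Heating 7 with N,N-dimethylformamide dimethyl acetal should give the enaminone (E)-3-(dimethylamino)-1-[2-(tert-butyldimethylsilyloxy)-6-(4-methoxybenzyloxy)-3-(3-methylbut-2-en-1-yl)-4-(triisopropylsilyloxy)phenyl]prop-2-en-1-one F4.
- Tosyl azide in CH2Cl2 should add to F4 and fragment to 9 with loss of the N-sulfonyl formamidine, a known diazo transfer to enaminones.

**Step 3.** The two ortho hydroxyls may not be discriminated well enough, giving a mixture of ethers. The fallback fixes the regiochemistry by construction and, as a side benefit, avoids step 1. It sets out from 1 and returns at 6.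
- Silylation of 1 with TIPSCl and imidazole should give the symmetric 1-[2,6-dihydroxy-4-(triisopropylsilyloxy)phenyl]ethanone F5.
- Mitsunobu reaction with one equivalent of 5 has no regiochemical choice and should give 1-[2-hydroxy-6-(4-methoxybenzyloxy)-4-(triisopropylsilyloxy)phenyl]ethanone F6.
- O-alkylation with tert-butyl 2-methylbut-3-en-2-yl carbonate under zerovalent palladium catalysis (Pd(PPh3)4, THF) should give the branched ether 1-[2-(4-methoxybenzyloxy)-6-(2-methylbut-3-en-2-yloxy)-4-(triisopropylsilyloxy)phenyl]ethanone F7.
- Aromatic Claisen rearrangement in hot toluene should deliver the prenyl group to the only free ortho carbon and so give 6.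

**Step 1.** Over-alkylation to di-C-prenyl and O-prenyl products may consume the material, because the mono-prenylated phenolate is no less nucleophilic than that of 1. The fallback replaces direct C-alkylation by O-alkylation and sigmatropic shift. It sets out from 1 and returns at 3.
- Pd(PPh3)4-catalysed reaction of 1 with one equivalent of tert-butyl 2-methylbut-3-en-2-yl carbonate should etherify the most acidic, para hydroxyl and give 1-[2,6-dihydroxy-4-(2-methylbut-3-en-2-yloxy)phenyl]ethanone F8.
- Aromatic Claisen rearrangement of F8 should place the prenyl group on either of the two equivalent ortho carbons and give 3.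

## Further compounds

F1 | step 6 | 1-[2-(tert-butyldimethylsilyloxy)-6-hydroxy-3-(3-methylbut-2-en-1-yl)-4-(triisopropylsilyloxy)phenyl]ethanone | CC(=O)c1c(O)cc(O[Si](C(C)C)(C(C)C)C(C)C)c(CC=C(C)C)c1O[Si](C)(C)C(C)(C)C
F2 | step 6 | (E)-3-(dimethylamino)-1-[2-(tert-butyldimethylsilyloxy)-6-hydroxy-3-(3-methylbut-2-en-1-yl)-4-(triisopropylsilyloxy)phenyl]prop-2-en-1-one | CN(C)/C=C/C(=O)c1c(O)cc(O[Si](C(C)C)(C(C)C)C(C)C)c(CC=C(C)C)c1O[Si](C)(C)C(C)(C)C
F3 | step 6 | 5-(tert-butyldimethylsilyloxy)-6-(3-methylbut-2-en-1-yl)-7-(triisopropylsilyloxy)-4H-chromen-4-one | O=c1ccoc2cc(O[Si](C(C)C)(C(C)C)C(C)C)c(CC=C(C)C)c(O[Si](C)(C)C(C)(C)C)c12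
F4 | step 5 | (E)-3-(dimethylamino)-1-[2-(tert-butyldimethylsilyloxy)-6-(4-methoxybenzyloxy)-3-(3-methylbut-2-en-1-yl)-4-(triisopropylsilyloxy)phenyl]prop-2-en-1-one | CN(C)/C=C/C(=O)c1c(OCc2ccc(OC)cc2)cc(O[Si](C(C)C)(C(C)C)C(C)C)c(CC=C(C)C)c1O[Si](C)(C)C(C)(C)C
F5 | step 3 | 1-[2,6-dihydroxy-4-(triisopropylsilyloxy)phenyl]ethanone | CC(=O)c1c(O)cc(O[Si](C(C)C)(C(C)C)C(C)C)cc1O
F6 | step 3 | 1-[2-hydroxy-6-(4-methoxybenzyloxy)-4-(triisopropylsilyloxy)phenyl]ethanone | CC(=O)c1c(OCc2ccc(OC)cc2)cc(O[Si](C(C)C)(C(C)C)C(C)C)cc1O
F7 | step 3 | 1-[2-(4-methoxybenzyloxy)-6-(2-methylbut-3-en-2-yloxy)-4-(triisopropylsilyloxy)phenyl]ethanone | CC(=O)c1c(OCc2ccc(OC)cc2)cc(O[Si](C(C)C)(C(C)C)C(C)C)cc1OC(C)(C)C=C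
F8 | step 1 | 1-[2,6-dihydroxy-4-(2-methylbut-3-en-2-yloxy)phenyl]ethanone | CC(=O)c1c(O)cc(OC(C)(C)C=C)cc1O
A1 | alternative 1 | (2S,4R)-5,7-bis(methoxymethoxy)-2-(4-methoxyphenyl)-6-(3-methylbut-2-en-1-yl)chroman-4-ol | COc1ccc([C@@H]2C[C@@H](O)c3c(cc(OCOC)c(CC=C(C)C)c3OCOC)O2)cc1
A2 | alternative 1 | (1R,3S)-1-[2-bromo-4,6-bis(methoxymethoxy)-5-(3-methylbut-2-en-1-yl)phenyl]-3-(4-methoxyphenyl)propane-1,3-diol | COc1ccc([C@@H](O)C[C@@H](O)c2c(Br)cc(OCOC)c(CC=C(C)C)c2OCOC)cc1
A3 | alternative 2 | (2S)-5,7-bis(methoxymethoxy)-2-(4-methoxyphenyl)-6-(3-methylbut-2-en-1-yl)chroman-4-one | COc1ccc([C@@H]2CC(=O)c3c(cc(OCOC)c(CC=C(C)C)c3OCOC)O2)cc1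
A4 | alternative 2 | methyl (3S)-3-hydroxy-3-(4-methoxyphenyl)propanoate | COC(=O)C[C@H](O)c1ccc(OC)cc1
A5 | alternative 2 | 3,5-bis(methoxymethoxy)-4-(3-methylbut-2-en-1-yl)-2-(trimethylsilyl)phenyl trifluoromethanesulfonate | COCOc1cc(OS(=O)(=O)C(F)(F)F)c([Si](C)(C)C)c(OCOC)c1CC=C(C)C
A6 | alternative 3 | (2S)-5-hydroxy-2-(4-methoxyphenyl)-6-(3-methylbut-2-en-1-yl)-7-(triisopropylsilyloxy)chroman-4-one | COc1ccc([C@@H]2CC(=O)c3c(cc(O[Si](C(C)C)(C(C)C)C(C)C)c(CC=C(C)C)c3O)O2)cc1
A7 | alternative 3 | (2S)-6-(2-diazoacetyl)-2-(4-methoxyphenyl)-2,3-dihydro-4H-pyran-4-one | COc1ccc([C@@H]2CC(=O)C=C(C(=O)C=[N+]=[N-])O2)cc1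
A8 | alternative 3 | triisopropyl[(5-methylhex-4-en-1-yn-1-yl)oxy]silane | CC(C)=CCC#CO[Si](C(C)C)(C(C)C)C(C)C
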